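A small charge of Q meets G in a closed, stirred flask, and X is the first adduct on the way to L. You want X after the same time in each new flask.

| setting | winter | noon | green | red | ochre |
|---|---|---|---|---|---|
| Q | 0.10 M | 0.10 M | 0.10 M | 0.10 M | 0.10 M |
| G | 0.11 M | 0.56 M | 0.0800 M | 0.150 M | 0.400 M |
| remark | run made earlier | run made earlier |  |  |  |
| time |  |  | 6.0 d | 6.0 d | 6.0 d |

| run | time / d | X / % | L / % |
|---|---|---|---|
| winter | 0.333 | 2.4 | 0.2 |
| winter | 0.833 | 6.6 | 0 |
| winter | 1.67 | 11.6 | 0.2 |
| winter | 4.00 | 22.1 | 1.0 |
| noon | 1.04 | 32.5 | 0.2 |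
| noon | 2.00 | 46.7 | 0.2 |
| noon | 3.00 | 54.4 | 0 |
| noon | 4.00 | 58.3 | 0.4 |

(standard deviation of a reading: 0.5 percentage points)

- amount of X at the end, in percent of the Q charged, for each flask in turn (green, red, ochre)

Fold the givens into one number. The first noon reading gives a second-order constant of 0.675 /M/d. Multiply it by the charged [G] and the time and you have the exposure, the pseudo-first-order count of e-foldings of Q if [G] stayed as charged. Red has 0.607, and Q left should then be exp(−exposure).

The noon readings at 0.393 and 0.756 bracket red, and between them you read 40.9% of X.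

Is one number enough? Winter's last reading, at exposure 0.297, should show 25.7% of X but reads 22.1%. That is a ratio of 0.860, read from readings with a scatter of 0.5 percentage points. So the exposure is not enough: winter gave less than its number promised. Applying that ratio to red, I would commit to 35.2%.

The forecast gives 22.8%, 36.7% and 56.5%, holding that “X is being drained into unseen intermediates”. Its red is a little above mine.

The flasks give 21.4%, 35.1% and 58.1%, so the forecast held.

    G + X → J (k = 2.70 × 10⁻⁶ /M/s)
    G ⇌ E (K = 0.490, k = 1.60 × 10⁻⁶ /s)
    G + D ⇌ L (K = 6.80 /M, k = 4.30 × 10⁻⁷ /M/s)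
    L → Z (k = 2.80 × 10⁻⁷ /s)
    G + J → D (k = 4.90 × 10⁻⁵ /M/s)
    Q + G → X (k = 9.30 × 10⁻⁶ /M/s)

Red ends with 62% of its Q, where the exposure promised 54.5%. The exposure actually delivered, −ln of the Q left, is 0.478, a ratio of 0.788 to the charged number. Red's 35.1% of X owes a part of its size to the turning of G into E, both ways, acting together with the length of the run: without that turning red gives 40.5% of X, and at 60.0 d it stands at 60.2%. Ochre, with exposure 1.62, ends with 27% of its Q and 51% of its G, a ratio of 0.798.

The data are simulated from invented constants, noise included.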